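**First entry.** I began with the easy step: each mole of reagent that reacted took one mole of substrate, and the catalyst could hold back little, since it was charged at 5.1 mM against 2.00 M of reagent. With 1.0 M of each substrate, the reagent's charge equalled both substrates together, so I kept the books in percent of that sum.

| flask | left-handed substrate | right-handed substrate | reagent | free catalyst | added ligand | remark | time |
|---|---|---|---|---|---|---|---|
| Tuesday's | 1 M | 1 M | 2 M | 5.1 mM | 29 mM | the very flask that is asked about, followed so far |  |
| Friday's | 1 M | 1 M | 2 M | 5.1 mM | 44 mM | run made earlier |  |
| flask | 1.0 M | 1.0 M | 2.00 M | 5.1 mM | 29 mM |  | 25 min |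

| run | time / min | right-handed substrate / % | left-handed substrate / % |
|---|---|---|---|
| Tuesday's | 0.667 | 48.4 | 39.2 |
| Tuesday's | 2.00 | 46.4 | 20.2 |
| Tuesday's | 3.00 | 41.3 | 10.7 |
| Tuesday's | 5.00 | 37.7 | 4.8 |
| Friday's | 2.00 | 44.9 | 21.8 |
| Friday's | 6.00 | 36.4 | 2.2 |
| Friday's | 12.0 | 30.0 | 0.8 |
| Friday's | 20.0 | 24.6 | 0 |

(scatter of a reading: 1 percentage point)

1. whether the excess of right-handed substrate over left-handed substrate among what is left of the two reaches 80% by 25 min (no / yes)
2. the highest excess of right-handed substrate over left-handed substrate among what is left of the two up to 25 min

- free catalyst is single-handed; left-handed substrate and right-handed substrate are mirror images of each other, charged as a racemate, each of them at the stated concentration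
- candidate steps: reagent + catalyst intermediate B -> free catalyst + right-handed product; free catalyst + right-handed substrate <-> catalyst intermediate B; 2 free catalyst <-> resting dimer; free catalyst + added ligand <-> idle complex; reagent + catalyst intermediate A -> free catalyst + left-handed product; free catalyst + left-handed substrate <-> catalyst intermediate A; left-handed product <-> right-handed product

**Frozen quantity.** Tuesday's reading at 5.00 min gave 8.30 for the selectivity factor, the logarithm of the fraction of left-handed substrate remaining divided by the same logarithm for right-handed substrate. I froze it, so that the left-handed fraction remaining was the right-handed fraction raised to that power.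

**Closing books.** An excess of 80% means right-handed over left-handed substrate of 9.00. The frozen factor then put right-handed substrate at 37.0% and left-handed at 4.11%. So by my books 45.9% of the reagent had gone to the left-handed substrate, 13.0% to the right-handed, and 41.1% stayed unspent: the reagent could pay for that excess.

**The forecast.** It stood at yes, with a top of 99.5%, on the ground “Nothing in the steps racemises substrate, so the excess only rises.”

**The result.** The flask gave yes and a top of >99.9%, reaching 80% at 5.09 min.

    reagent + catalyst intermediate B → free catalyst + right-handed product (k = 14.5 M⁻¹ min⁻¹)
    free catalyst + right-handed substrate ⇌ catalyst intermediate B (K = 2.60 M⁻¹, k = 808 M⁻¹ min⁻¹)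
    2 free catalyst ⇌ resting dimer, settled at all times (K = 95.2 M⁻¹)
    free catalyst + added ligand ⇌ idle complex, settled at all times (K = 18.0 M⁻¹)
    reagent + catalyst intermediate A → free catalyst + left-handed product (k = 290 M⁻¹ min⁻¹)
    free catalyst + left-handed substrate ⇌ catalyst intermediate A (K = 8.20 M⁻¹, k = 470 M⁻¹ min⁻¹)
    left-handed product ⇌ right-handed product (k = 0.163 min⁻¹)

**Reagent's split.** At 1.50 min the flask's reagent was feeding left-handed product 4.6 times as fast as right-handed product. By 25.0 min the flask held 0% left-handed substrate and 20.1% right-handed. It passed the wanted excess with 38.2% right-handed substrate left, where the frozen factor had said 37.0%. On Friday's flask, with 44 mM of added ligand, the factor turned 30.0% of right-handed substrate at 12.0 min into 0.720% of left-handed, and the reading was 0.8%, with a scatter of 1 percentage point.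

(The earlier runs and the new flask were computed for an exercise.)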